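The chroman is opened at O1–C2, and the acyclic chain that remains is cut twice at C4. This methine carries naphthalene C1′ and ring-A carbon C4a and sits next to the C3 methylene. That is the pattern left when the CH2 end of a terminal alkene is arylated twice. One palladium-catalysed operation therefore joins a naphthalene-1-diazonium salt, a 2,6-dioxygenated phenylboronic acid and O-protected (S)-but-3-en-2-ol. It makes C4–C1′, C4–C4a and the C4 stereocentre without closing a ring. The alkene precursor carries its oxygen as a benzyl carbonate, so one hydrogenolysis frees all three hydroxyls. Mitsunobu closure with inversion at C2 then gives the trans-(2R,4S)-chroman.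

Key step: step 8

Remark (numbering): chain carbons carry chroman numbers throughout (O1, C2 with CH3, C3, C4, C4a, C5 with OH, C8a); primed numbers belong to the naphthalene.
Remark (stereochemistry): the target SMILES reads as 2R,4S with methyl and naphthyl trans; the open chain must be 2S,4S, because C2 is inverted in the last step and the CIP order at C4 (dioxygenated aryl > naphthyl > C3 > H) does not change.
Remark (protecting group): a benzyl carbonate is chosen at C2–O because allylic carbonates are a proven alkene class for this type of coupling, because the acyl group makes C2–H less hydridic and offers a carbonyl donor to cationic palladium, and because it leaves in the same hydrogenolysis as the aryl benzyl ethers.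
Remark (assumption): the enantiomer of the chiral phosphate that is matched to the S-configured carbonate cannot be predicted, so both commercial enantiomers are to be tried; since C2 is fixed, the C4 epimers are diastereomers and can be separated on silica.
Remark (palladium species): only the η3-naphthylmethyl complex is numbered, drawn in its η1 form without counter-ion.

Step 1
Reactants: 1 naphthalene-1,8-diol
Product: 2 1,8-dimethoxynaphthalene
Conditions: MeI, K2CO3, DMF, rt to 40 °C
Reagents that add atoms: iodomethane, CI
Why: Williamson ether synthesis: carbonate deprotonates both peri phenols and each phenoxide attacks iodomethane by SN2, with no other reactive site in 1.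

Step 2
Reactants: 2 1,8-dimethoxynaphthalene
Product: 3 1-bromo-4,5-dimethoxynaphthalene
Conditions: NBS (1.0 equiv), MeCN, 0 °C to rt, dark
Reagents that add atoms: N-bromosuccinimide, O=C1CCC(=O)N1Br
Why: Electrophilic aromatic bromination: C4, para to a methoxy group, is the most activated open position of 2, and one equivalent of NBS in acetonitrile should stop at the monobromide, which fixes the 1,4,5-pattern more cleanly than nitration of so oxidisable an arene would.

Step 3
Reactants: 3 1-bromo-4,5-dimethoxynaphthalene
Product: 5 4,5-dimethoxynaphthalen-1-amine, via ketimine 4 (not isolated)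
Conditions: Ph2C=NH, Pd2(dba)3 (cat.), rac-BINAP (cat.), NaOtBu, toluene, 90 °C; then 1 M aq HCl, THF, rt; NaOH work-up
Reagents that add atoms: benzophenone imine, N=C(c1ccccc1)c1ccccc1
Why: Buchwald–Hartwig amination with benzophenone imine as an ammonia surrogate gives ketimine 4, whose C=N bond is hydrolysed by dilute acid at room temperature while the aryl methyl ethers stay untouched.

Step 4
Reactants: 5 4,5-dimethoxynaphthalen-1-amine
Product: 6 4,5-dimethoxynaphthalene-1-diazonium tetrafluoroborate
Conditions: 48% aq HBF4, t-BuONO, EtOH, 0 °C; precipitation with Et2O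
Reagents that add atoms: tert-butyl nitrite, CC(C)(C)ON=O; tetrafluoroboric acid, [H+].F[B-](F)(F)F
Why: Diazotisation of a primary arylamine with an alkyl nitrite in tetrafluoroboric acid: the amine is kept protonated so that azo self-coupling is held back, the para methoxy group stabilises the diazonium ion, and the halide-free tetrafluoroborate should fall out on adding ether.

Step 5
Reactants: 7 2-bromoresorcinol
Product: 8 1,3-bis(benzyloxy)-2-bromobenzene
Conditions: BnBr, K2CO3, DMF, rt
Reagents that add atoms: benzyl bromide, BrCc1ccccc1
Why: Williamson ether synthesis on both phenols, the aryl bromide being inert to carbonate and benzyl bromide.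

Step 6
Reactants: 8 1,3-bis(benzyloxy)-2-bromobenzene
Product: 11 2,6-bis(benzyloxy)phenylboronic acid, via aryllithium 9 (not isolated), via lithium aryltriisopropoxyborate 10 (not isolated)
Conditions: n-BuLi, THF, −78 °C; B(OiPr)3, −78 to 0 °C; 1 M aq HCl, 0 °C
Reagents that add atoms: triisopropyl borate, CC(C)OB(OC(C)C)OC(C)C; water, O; n-butyllithium, [Li]CCCC (lithium of 9 and 10 only)
Why: Bromine–lithium exchange at −78 °C is faster than deprotonation of the benzylic ether CH2 groups and puts the metal exactly between the two oxygens, the aryllithium is trapped by the borate ester (electrophilic borylation), and brief cold hydrolysis frees the boronic acid before protodeboronation can set in.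

Step 7
Reactants: 12 (S)-but-3-en-2-ol
Product: 13 benzyl (S)-but-3-en-2-yl carbonate
Conditions: CbzCl, pyridine, DMAP (cat.), CH2Cl2, 0 °C to rt
Reagents that add atoms: benzyl chloroformate, O=C(Cl)OCc1ccccc1
Why: O-Acylation of the alcohol by the chloroformate (carbonate formation) breaks only the O–H bond, so C2 keeps its S configuration and the alkene is untouched.

Step 8
Reactants: 13 benzyl (S)-but-3-en-2-yl carbonate; 6 4,5-dimethoxynaphthalene-1-diazonium tetrafluoroborate; 11 2,6-bis(benzyloxy)phenylboronic acid
Product: 15 benzyl (2S,4S)-4-[2,6-bis(benzyloxy)phenyl]-4-(4,5-dimethoxynaphthalen-1-yl)butan-2-yl carbonate, via π-naphthylmethylpalladium cation 14 (not isolated)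
Conditions: 6 (1.5 equiv), 11 (2 equiv, in portions), Pd2(dba)3 (5 mol %), TRIP phosphoric acid (matched enantiomer, 12 mol %), NaHCO3, MTBE, 0 °C to rt; chromatographic removal of any C4 epimer
Reagents that add atoms: none
Why: Proposed new method: oxidative addition of Pd(0) to 6 with loss of N2 gives a cationic naphthylpalladium that adds across the alkene of 13 with the aryl group on the unhindered CH2 terminus (C4–C1′, the Heck–Matsuda half), after which syn β-hydride elimination of a benzylic C4–H and re-addition of Pd–H in the opposite sense move the metal to C4, where η3 binding over C4–C1′–C2′ gives 14. Base-assisted transmetalation from 11 and stereoretentive reductive elimination then form C4–C4a by ipso substitution at boron, so the crowded carbon between the two oxygens never has to act as an aromatic nucleophile, and no ring is closed. The closest known reaction type is the Pd(0)-catalysed three-component 1,1-diarylation of ethylene, allylic carbonates and acrylates with aryldiazonium salts and arylboronic acids, including its enantioselective form under chiral-anion phase transfer, in which a branched chiral allylic carbonate, a 1-naphthyl diazonium salt and a 2,6-disubstituted boronic acid have not been combined. C4 is the only new stereocentre: its configuration follows from the alkene face taken in the carbopalladation, is carried along because the hydride relay is suprafacial while palladium stays bound, and is governed by the chiral phosphate paired with the cationic metal, the adjacent C2 centre with its carbonyl donor acting as matched or mismatched partner. The step needs 1,1- rather than 1,2-diarylation or Heck termination, which the strongly stabilised naphthylmethyl η3 complex secures, and migration away from C2, which the electron-poor carbonate favours by making C2–H less hydridic than in an ether. C2 is not touched and stays S.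

Step 9
Reactants: 15 benzyl (2S,4S)-4-[2,6-bis(benzyloxy)phenyl]-4-(4,5-dimethoxynaphthalen-1-yl)butan-2-yl carbonate
Product: 16 (2S,4S)-4-(2,6-dihydroxyphenyl)-4-(4,5-dimethoxynaphthalen-1-yl)butan-2-ol
Conditions: H2 (1 atm), 10% Pd/C, EtOAc/MeOH, rt
Reagents that add atoms: none
Why: Catalytic hydrogenolysis cleaves the three O–CH2Ph bonds, the carbonic half-ester so formed at C2 loses CO2 by itself, and under neutral conditions at one atmosphere the naphthalene, the methyl ethers and both stereocentres (C4 carries no heteroatom) are left alone.

Step 10
Reactants: 16 (2S,4S)-4-(2,6-dihydroxyphenyl)-4-(4,5-dimethoxynaphthalen-1-yl)butan-2-ol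
Product: 17 cladonaphchrom A, (2R,4S)-4-(4,5-dimethoxynaphthalen-1-yl)-2-methylchroman-5-ol (2,4-trans)
Conditions: PPh3, DIAD, THF (0.01 M), 0 °C to rt
Reagents that add atoms: none
Why: Intramolecular Mitsunobu etherification: only the aliphatic C2 hydroxyl is activated on phosphorus and a phenol oxygen displaces it by SN2 (6-exo-tet) with inversion from S to R, the two phenols being interchanged by rotation about C4–C4a so that either gives the same chroman, while C4 is untouched and ends trans to the methyl group.

Compound list
1 | naphthalene-1,8-diol | Oc1cccc2cccc(O)c12 | starting material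
2 | 1,8-dimethoxynaphthalene | COc1cccc2cccc(OC)c12 | intermediate
3 | 1-bromo-4,5-dimethoxynaphthalene | COc1cccc2c(Br)ccc(OC)c12 | intermediate
4 | N-(4,5-dimethoxynaphthalen-1-yl)-1,1-diphenylmethanimine | COc1cccc2c(N=C(c3ccccc3)c3ccccc3)ccc(OC)c12 | intermediate (not isolated)
5 | 4,5-dimethoxynaphthalen-1-amine | COc1cccc2c(N)ccc(OC)c12 | intermediate
6 | 4,5-dimethoxynaphthalene-1-diazonium tetrafluoroborate | COc1cccc2c([N+]#N)ccc(OC)c12.F[B-](F)(F)F | intermediate
7 | 2-bromoresorcinol | Oc1cccc(O)c1Br | starting material
8 | 1,3-bis(benzyloxy)-2-bromobenzene | Brc1c(OCc2ccccc2)cccc1OCc1ccccc1 | intermediate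
9 | [2,6-bis(benzyloxy)phenyl]lithium | [Li]c1c(OCc2ccccc2)cccc1OCc1ccccc1 | intermediate (not isolated)
10 | lithium [2,6-bis(benzyloxy)phenyl]triisopropoxyborate | [Li+].CC(C)O[B-](OC(C)C)(OC(C)C)c1c(OCc2ccccc2)cccc1OCc1ccccc1 | intermediate (not isolated)
11 | 2,6-bis(benzyloxy)phenylboronic acid | OB(O)c1c(OCc2ccccc2)cccc1OCc1ccccc1 | intermediate
12 | (S)-but-3-en-2-ol | C=C[C@H](C)O | starting material
13 | benzyl (S)-but-3-en-2-yl carbonate | C=C[C@H](C)OC(=O)OCc1ccccc1 | intermediate
14 | [(1S,3S)-3-(benzyloxycarbonyloxy)-1-(4,5-dimethoxynaphthalen-1-yl)butyl]palladium(1+), η3 over C4–C1′–C2′, drawn η1, phosphate counter-ion omitted | COc1cccc2c([C@@H]([Pd+])C[C@H](C)OC(=O)OCc3ccccc3)ccc(OC)c12 | intermediate (not isolated)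
15 | benzyl (2S,4S)-4-[2,6-bis(benzyloxy)phenyl]-4-(4,5-dimethoxynaphthalen-1-yl)butan-2-yl carbonate | COc1cccc2c([C@@H](c3c(OCc4ccccc4)cccc3OCc3ccccc3)C[C@H](C)OC(=O)OCc3ccccc3)ccc(OC)c12 | intermediate
16 | (2S,4S)-4-(2,6-dihydroxyphenyl)-4-(4,5-dimethoxynaphthalen-1-yl)butan-2-ol | COc1cccc2c([C@@H](c3c(O)cccc3O)C[C@H](C)O)ccc(OC)c12 | intermediate
17 | cladonaphchrom A, (2R,4S)-4-(4,5-dimethoxynaphthalen-1-yl)-2-methylchroman-5-ol | COc1cccc2c([C@@H]3C[C@@H](C)Oc4cccc(O)c43)ccc(OC)c12 | target

Total step count: 10. Longest linear sequence: 7 (steps 1, 2, 3, 4, 8, 9, 10).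

Steps most likely to fail

Step 8 (the labelled step).
- **What may go wrong:**
  - The styrene may leave Pd–H before re-addition (Heck termination).
  - Loss of hydride or carbonate toward C2 may compete.
  - Idle Pd(0) may ionise the allylic carbonate. Phosphine-free palladium and the very fast oxidative addition to the diazonium ion argue against this.
  - Protodeboronation may outrun the slow transmetalation of a boronic acid flanked by two benzyloxy groups.
  - Face selection at C4 may be poor.
- **Fallback:** the three-component coupling is given up and both C4–aryl bonds are made by known polar reactions. The fallback sets out from 12, from 9 (made from 8 as in step 6) and from 2, and comes back at 16.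
  - Alcohol 12 is benzylated (NaH, BnBr, THF) to (S)-3-(benzyloxy)but-1-ene F1.
  - Hydroboration with 9-BBN gives the B-alkyl-9-borabicyclononane F2, which is oxidised in the same flask (NaOH, H2O2) to (S)-3-(benzyloxy)butan-1-ol F3.
  - Dess–Martin oxidation then gives (S)-3-(benzyloxy)butanal F4.
  - Addition of aryllithium 9 at −78 °C forms C4–C4a and gives (3S)-3-(benzyloxy)-1-[2,6-bis(benzyloxy)phenyl]butan-1-ol F5. It is a mixture of carbinol epimers, which does not matter because this centre is ionised next.
  - Catalytic Friedel–Crafts benzylation of an excess of 2 with F5 (Bi(OTf)3, CH2Cl2, 0 °C) passes through a cation stabilised by the two ortho oxygens. Naphthalene 2 attacks it through C4, the position that is also brominated in step 2, and C4–C1′ is formed.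
  - No reliable control at C4 is expected. 1-{(1S,3S)-3-(benzyloxy)-1-[2,6-bis(benzyloxy)phenyl]butyl}-4,5-dimethoxynaphthalene F6 is separated from its C4 epimer on silica.
  - Hydrogenolysis under the conditions of step 9 turns F6 into 16.

Step 4.
- **What may go wrong:** the electron-rich amine may be oxidised by the nitrite, the diazonium ion may couple with amine not yet consumed, and the salt may lose nitrogen on drying.
- **Fallback:** the diazonium ion is stored in masked form. The fallback sets out from 5 and comes back at 6.
  - Amine 5 is diazotised in cold aqueous HCl with NaNO2, where it is fully protonated, to give 4,5-dimethoxynaphthalene-1-diazonium chloride F7 in solution.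
  - This solution is run at once into pyrrolidine and K2CO3 to give (E)-1-[(4,5-dimethoxynaphthalen-1-yl)diazenyl]pyrrolidine F8, a neutral triazene that can be chromatographed and kept.
  - HBF4·OEt2 in Et2O at 0 °C cleaves the N–N single bond and should precipitate 6 just before it is needed.

Step 10.
- **What may go wrong:** closure may be slow because the phenol oxygens are shielded by the naphthyl group at C4. Elimination toward C3, or capture of the activated alcohol by the hydrazide, could then compete.
- **Fallback:** activation and displacement are separated, and a phenoxide serves as the nucleophile. The fallback sets out from 15 and comes back at 17.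
  - Methanolysis of the carbonate (K2CO3, MeOH, rt) gives (2S,4S)-4-[2,6-bis(benzyloxy)phenyl]-4-(4,5-dimethoxynaphthalen-1-yl)butan-2-ol F9.
  - Mesylation (MsCl, Et3N, CH2Cl2, 0 °C) gives its methanesulfonate F10.
  - Hydrogenolysis (H2, Pd/C, EtOAc) gives (2S,4S)-4-(2,6-dihydroxyphenyl)-4-(4,5-dimethoxynaphthalen-1-yl)butan-2-yl methanesulfonate F11.
  - K2CO3 in acetone closes the ring by intramolecular SN2 with the same inversion at C2 to give 17.

Further compounds
F1 | step 8 | (S)-3-(benzyloxy)but-1-ene | C=C[C@H](C)OCc1ccccc1
F2 | step 8 | 9-[(3S)-3-(benzyloxy)butyl]-9-borabicyclo[3.3.1]nonane | B1(CC[C@H](C)OCc2ccccc2)C2CCCC1CCC2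
F3 | step 8 | (S)-3-(benzyloxy)butan-1-ol | OCC[C@H](C)OCc1ccccc1
F4 | step 8 | (S)-3-(benzyloxy)butanal | O=CC[C@H](C)OCc1ccccc1
F5 | step 8 | (3S)-3-(benzyloxy)-1-[2,6-bis(benzyloxy)phenyl]butan-1-ol (both C1 epimers) | OC(C[C@H](C)OCc1ccccc1)c1c(OCc2ccccc2)cccc1OCc1ccccc1
F6 | step 8 | 1-{(1S,3S)-3-(benzyloxy)-1-[2,6-bis(benzyloxy)phenyl]butyl}-4,5-dimethoxynaphthalene | COc1cccc2c([C@@H](c3c(OCc4ccccc4)cccc3OCc3ccccc3)C[C@H](C)OCc3ccccc3)ccc(OC)c12
F7 | step 4 | 4,5-dimethoxynaphthalene-1-diazonium chloride | COc1cccc2c([N+]#N)ccc(OC)c12.[Cl-]
F8 | step 4 | (E)-1-[(4,5-dimethoxynaphthalen-1-yl)diazenyl]pyrrolidine | COc1cccc2c(/N=N/N3CCCC3)ccc(OC)c12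
F9 | step 10 | (2S,4S)-4-[2,6-bis(benzyloxy)phenyl]-4-(4,5-dimethoxynaphthalen-1-yl)butan-2-ol | COc1cccc2c([C@@H](c3c(OCc4ccccc4)cccc3OCc3ccccc3)C[C@H](C)O)ccc(OC)c12
F10 | step 10 | (2S,4S)-4-[2,6-bis(benzyloxy)phenyl]-4-(4,5-dimethoxynaphthalen-1-yl)butan-2-yl methanesulfonate | COc1cccc2c([C@@H](c3c(OCc4ccccc4)cccc3OCc3ccccc3)C[C@H](C)OS(C)(=O)=O)ccc(OC)c12
F11 | step 10 | (2S,4S)-4-(2,6-dihydroxyphenyl)-4-(4,5-dimethoxynaphthalen-1-yl)butan-2-yl methanesulfonate | COc1cccc2c([C@@H](c3c(O)cccc3O)C[C@H](C)OS(C)(=O)=O)ccc(OC)c12
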